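The C4/C5/C10 triad of ring A is that of (+)-podocarpic acid, so its aromatic ring C is excised with RuO4, which also opens ring B between C8 and C9. Ring B is rebuilt by a SmI2 ketyl–olefin cyclization that exploits the vicinal pair C8 (tertiary carbinol with the C17 methyl) and C9 (methine with the side chain): the C8 methyl ketone adds 6-exo to C9 of a C9=C11 allylic sulfide on C10, and loss of thiophenolate leaves a C9 vinyl group. One operation gives the C8–C9 bond, both new stereocentres and the handle for a B-alkyl Suzuki coupling that completes the diene.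

Key step: step 7

Remarks on the chemistry: labdane numbering (C1–C20) is kept for every compound, also for the monocyclic seco intermediates; α is the face of H-5, β the face of the C10 methyl. Compound 7 is drawn as the Z isomer expected from a non-stabilized ylide; the geometry of this alkene is erased in step 7. 4-Acetoxy-3-methoxycinnamic acid (17) is taken as a purchased compound.

Step 1
Reactants: 1 (+)-podocarpic acid
Product: 2 methyl podocarpate
Conditions: MeI, KHCO3, DMF, rt
Reagents that add atoms: iodomethane, CI
Why: SN2 O-alkylation of the carboxylate esterifies the hindered axial C19 acid while the phenol, not deprotonated by bicarbonate, stays free; this marks C19 as an ester before two further acids are made.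

Step 2
Reactants: 2 methyl podocarpate
Product: 3 seco-diacid (19-methyl ester of 11,12,13,14-tetranor-8,9-secopodocarpane-8,9,19-trioic acid)
Conditions: RuCl3·xH2O (5 mol %), NaIO4 (15 equiv), CCl4/MeCN/H2O, rt
Reagents that add atoms: sodium periodate, [Na+].[O-]I(=O)(=O)=O; water, O
Why: RuO4 generated catalytically degrades the electron-rich phenol ring to carboxylic acids at the two ring-fusion carbons C8 and C9 (oxidative arene degradation), C11–C14 leaving as CO2; the quaternary centres C4 and C10, H-5 and the hindered ester are not affected.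

Step 3
Reactants: 3 seco-diacid
Product: 4 C9 acid diester (8,19-dimethyl ester of the triacid)
Conditions: MeOH, H2SO4 (cat.), rt
Reagents that add atoms: methanol, CO
Why: Fischer esterification is fast at the unhindered C8 acid of the propanoic chain and very slow at the tertiary C9 acid on quaternary C10, so only the C8 acid should be esterified.

Step 4
Reactants: 4 C9 acid diester
Product: 6 C9 aldehyde diester, via acid chloride 5 (not isolated)
Conditions: (COCl)2, DMF (cat.), CH2Cl2, 0 °C to rt; evaporate; LiAlH(OtBu)3 (1.05 equiv), THF, −78 °C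
Reagents that add atoms: oxalyl chloride, ClC(=O)C(=O)Cl (chlorine of 5 only)
Why: the acid chloride is reduced by the bulky, mild hydride only as far as the aldehyde at −78 °C (acid chloride to aldehyde reduction) and both methyl esters survive; C10 is quaternary, so the aldehyde cannot epimerize.

Step 5
Reactants: 6 C9 aldehyde diester
Product: 7 (Z)-allyl phenyl sulfide diester
Conditions: CH2=CHPPh3Br, PhSNa, THF/DMF, 0 °C to rt; then 6, rt to 50 °C
Reagents that add atoms: vinyltriphenylphosphonium bromide, C=C[P+](c1ccccc1)(c1ccccc1)c1ccccc1.[Br-]; sodium benzenethiolate, [Na+].[S-]c1ccccc1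
Why: conjugate addition of the thiolate to the vinylphosphonium salt gives the non-stabilized ylide Ph3P=CH–CH2SPh, which olefinates the non-enolizable aldehyde (Wittig reaction) mainly to the Z alkene and adds C11 and C12 with an allylic leaving group; the esters are not attacked.

Step 6
Reactants: 7 (Z)-allyl phenyl sulfide diester
Product: 9 keto allyl sulfide (C8 methyl ketone), via Weinreb amide 8 (not isolated)
Conditions: MeNHOMe·HCl, i-PrMgCl, THF, −20 °C; then MeMgBr, 0 °C; aq. NH4Cl
Reagents that add atoms: N,O-dimethylhydroxylamine hydrochloride, CNOC.Cl (N(OMe)Me of 8 only); methylmagnesium bromide, C[Mg]Br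
Why: the magnesium amide converts only the unhindered C8 ester into the Weinreb amide, whose chelated adduct with MeMgBr releases the methyl ketone (C17 installed) on work-up (Weinreb ketone synthesis); the neopentyl C19 ester and the sulfide are inert.

Step 7
Reactants: 9 keto allyl sulfide
Product: 10 methyl 8α-hydroxy-13,14,15,16-tetranorlabd-11-en-19-oate
Conditions: SmI2 (0.1 M in THF, 3 equiv), HMPA (12 equiv), THF, 0 °C to rt, slow addition of 9; aq. NH4Cl
Reagents that add atoms: none
Why: Electron transfer from SmI2–HMPA to the C8 ketone gives the samarium ketyl, whose carbon adds to C9 of the tethered alkene; the C11 radical then loses PhS• by β-scission (or, after a second electron transfer, thiolate from the alkylsamarium), which leaves the C11=C12 vinyl group. The closest known reaction type is the SmI2-mediated ketyl–olefin cyclization followed by β-elimination of an allylic leaving group. Ring B closes in the 6-exo-trig mode through a chair fused to ring A in which the tethers on C5 and C10 are both equatorial, so only the trans-decalin can form. At C8 the bulky, HMPA-solvated O–Sm group should take the equatorial α position and leave the methyl axial β, and at C9 the alkenyl carbon C11 should lie equatorial β and trans to the oxygen, so that H-9 ends α. The step needs reduction of the ketone alone in the presence of the hindered ester and the sulfide, and cyclization faster than ketyl protonation or pinacol coupling; the absence of a proton source, high dilution and the short tether held on adjacent ring carbons should secure this.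

Step 8
Reactants: 11 methyl vinyl ketone
Product: 13 buta-1,3-dien-2-yl trifluoromethanesulfonate, via lithium dienolate 12 (not isolated)
Conditions: LiN(iPr)2, THF, −78 °C, slow addition of 11; then PhNTf2, −78 to 0 °C
Reagents that add atoms: N-phenylbis(trifluoromethanesulfonimide), O=S(=O)(N(c1ccccc1)S(=O)(=O)C(F)(F)F)C(F)(F)F; lithium diisopropylamide, [Li]N(C(C)C)C(C)C (lithium of 12 only)
Why: kinetic deprotonation at the only enolizable position gives the cross-conjugated lithium dienolate, which is O-sulfonylated by the triflimide (enol triflate formation); slow addition of the enone to the base at −78 °C suppresses Michael oligomerization.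

Step 9
Reactants: 10 methyl 8α-hydroxy-13,14,15,16-tetranorlabd-11-en-19-oate; 13 buta-1,3-dien-2-yl trifluoromethanesulfonate
Product: 15 methyl 8α-hydroxylabda-13(16),14-dien-19-oate, via B-alkyl-9-BBN borane 14 (not isolated)
Conditions: 9-BBN-H (2.5 equiv), THF, 0 °C to rt; then 13, PdCl2(dppf) (5 mol %), aq. K3PO4, THF/DMF, 50 °C
Reagents that add atoms: 9-borabicyclo[3.3.1]nonane, B1C2CCCC1CCC2 (boron residue of 14 only)
Why: 9-BBN adds to the only alkene with boron at terminal C12 (anti-Markovnikov hydroboration), and the B-alkyl Suzuki–Miyaura coupling with the dienyl triflate forms the C12–C13 bond with the 2-substituted buta-1,3-diene intact; using C12 as the nucleophile avoids a C12 leaving group that the 8-hydroxyl could displace, and no stereocentre is touched.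

Step 10
Reactants: 15 methyl 8α-hydroxylabda-13(16),14-dien-19-oate
Product: 16 labda-13(16),14-diene-8α,19-diol
Conditions: LiAlH4, THF, 0 °C to reflux; aq. NaOH work-up
Reagents that add atoms: none
Why: hydride reduction of the hindered axial C19 methyl ester to the primary alcohol (ester reduction with LiAlH4); the unactivated diene and the tertiary alcohol should not react and no stereocentre is involved.

Step 11
Reactants: 16 labda-13(16),14-diene-8α,19-diol; 17 (E)-4-acetoxy-3-methoxycinnamic acid
Product: 19 8α-hydroxylabda-13(16),14-dien-19-yl (E)-ferulate (CNP0142252.1), via aryl acetate 18 (not isolated)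
Conditions: 17 (1.5 equiv), EDC·HCl, DMAP, CH2Cl2, rt; then pyrrolidine, rt
Reagents that add atoms: none
Why: carbodiimide/DMAP (Steglich) esterification acylates only the primary C19 hydroxyl because the tertiary 8-hydroxyl is too hindered, and pyrrolidine added to the same flask cleaves the more electrophilic aryl acetate by aminolysis without touching the neopentyl cinnamate or its E double bond.

Compound list

1 | (+)-podocarpic acid (12-hydroxypodocarpa-8,11,13-trien-19-oic acid; 4α-Me, 4β-CO2H, 5α-H, 10β-Me) | Oc1ccc2c(c1)[C@@]1(C)CCC[C@](C)(C(=O)O)[C@@H]1CC2 | starting material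
2 | methyl podocarpate (methyl 12-hydroxypodocarpa-8,11,13-trien-19-oate) | Oc1ccc2c(c1)[C@@]1(C)CCC[C@](C)(C(=O)OC)[C@@H]1CC2 | intermediate
3 | seco-diacid, 3-[(1R,2S,6S)-2-carboxy-6-(methoxycarbonyl)-2,6-dimethylcyclohexyl]propanoic acid (C10: β-Me, α-CO2H; C5: α-H, β-chain; C4: α-Me, β-CO2Me) | OC(=O)[C@@]1(C)CCC[C@](C)(C(=O)OC)[C@@H]1CCC(=O)O | intermediate
4 | C9 acid diester: as 3, but with the propanoic (C8) acid as its methyl ester and the C9 acid on C10 free | OC(=O)[C@@]1(C)CCC[C@](C)(C(=O)OC)[C@@H]1CCC(=O)OC | intermediate
5 | C9 acid chloride of 4 | ClC(=O)[C@@]1(C)CCC[C@](C)(C(=O)OC)[C@@H]1CCC(=O)OC | intermediate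
6 | C9 aldehyde diester: ring A of 3 with 10α-CHO, 10β-Me, 5β-CH2CH2CO2Me, 4β-CO2Me, 4α-Me | O=C[C@@]1(C)CCC[C@](C)(C(=O)OC)[C@@H]1CCC(=O)OC | intermediate
7 | (Z)-allyl phenyl sulfide diester: as 6, with (Z)-CH=CH–CH2SPh (C9=C11–C12) in place of CHO | c1ccccc1SC/C=C\[C@@]1(C)CCC[C@](C)(C(=O)OC)[C@@H]1CCC(=O)OC | intermediate
8 | Weinreb amide: as 7, with C8 as C(=O)N(OMe)Me | c1ccccc1SC/C=C\[C@@]1(C)CCC[C@](C)(C(=O)OC)[C@@H]1CCC(=O)N(C)OC | intermediate
9 | keto allyl sulfide: as 7, with the C5 chain as CH2CH2C(=O)CH3 (C8 methyl ketone, C17 methyl) | c1ccccc1SC/C=C\[C@@]1(C)CCC[C@](C)(C(=O)OC)[C@@H]1CCC(C)=O | intermediate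
10 | methyl 8α-hydroxy-13,14,15,16-tetranorlabd-11-en-19-oate (trans-decalin; 8β-Me, 9α-H, 9β-vinyl) | C=C[C@@H]1[C@@]2(C)CCC[C@](C)(C(=O)OC)[C@@H]2CC[C@@]1(C)O | intermediate
11 | methyl vinyl ketone (but-3-en-2-one) | C=CC(C)=O | starting material
12 | lithium buta-1,3-dien-2-olate | C=CC(=C)O[Li] | intermediate
13 | buta-1,3-dien-2-yl trifluoromethanesulfonate | C=CC(=C)OS(=O)(=O)C(F)(F)F | intermediate
14 | methyl 12-(9-borabicyclo[3.3.1]nonan-9-yl)-8α-hydroxy-13,14,15,16-tetranorlabdan-19-oate | C1CC2CCCC(C1)B2CC[C@@H]1[C@@]2(C)CCC[C@](C)(C(=O)OC)[C@@H]2CC[C@@]1(C)O | intermediate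
15 | methyl 8α-hydroxylabda-13(16),14-dien-19-oate | C=CC(=C)CC[C@@H]1[C@@]2(C)CCC[C@](C)(C(=O)OC)[C@@H]2CC[C@@]1(C)O | intermediate
16 | labda-13(16),14-diene-8α,19-diol | C=CC(=C)CC[C@@H]1[C@@]2(C)CCC[C@](C)(CO)[C@@H]2CC[C@@]1(C)O | intermediate
17 | (E)-4-acetoxy-3-methoxycinnamic acid (O-acetylferulic acid) | CC(=O)Oc1ccc(/C=C/C(=O)O)cc1OC | starting material
18 | 8α-hydroxylabda-13(16),14-dien-19-yl (E)-3-(4-acetoxy-3-methoxyphenyl)prop-2-enoate | C=CC(=C)CC[C@@H]1[C@@]2(C)CCC[C@](C)(COC(=O)/C=C/c3ccc(OC(C)=O)c(OC)c3)[C@@H]2CC[C@@]1(C)O | intermediate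
19 | CNP0142252.1, 8α-hydroxylabda-13(16),14-dien-19-yl (E)-ferulate, (4S,5R,8R,9R,10S) | C=CC(=C)CC[C@@H]1[C@@]2(C)CCC[C@](C)(COC(=O)/C=C/c3ccc(O)c(OC)c3)[C@@H]2CC[C@@]1(C)O | target

Total step count: 11. Longest linear sequence: 10 steps (steps 1 to 7, then 9 to 11); step 8 prepares the coupling partner.

Steps most likely to fail

1. Step 7 (key step). The 6-exo addition of the ketyl to the hindered, unactivated C9=C11 bond may be slower than ketyl protonation or pinacol coupling, and the preference for an equatorial O–Sm group at C8 may be incomplete (poor facial selectivity at C8). The fallback replaces the radical closure by a two-electron allyl-metal addition. It sets out from 9, whose sulfide is oxidized with mCPBA (2.1 equiv, CH2Cl2, 0 °C) to the allyl sulfone F1. Zerovalent palladium (Pd(PPh3)4) ionizes the sulfone, and Et2Zn (THF, rt) turns the allyl complex into an allylzinc species that adds through its C9 terminus to the C8 ketone in a closed six-membered transition state (umpolung carbonyl allylation). This comes back to the route at 10.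

2. Step 5. Reversible loss of thiolate from the β-thio ylide and slow attack on the neopentyl aldehyde may leave 6 unconverted. The fallback uses alkene metathesis instead of a heteroatom-bearing ylide. It sets out from 6: Wittig methylenation (Ph3PCH3Br, KOtBu, THF) should give the vinyl diester F2, and cross-metathesis with allyl phenyl sulfide (second-generation Hoveyda–Grubbs catalyst, CH2Cl2, 40 °C) the (E)-allyl sulfide F3. The protocol of step 6 then leads, by way of the Weinreb amide F4 formed in the flask, to the (E)-keto sulfide F5. Under the conditions of step 7, F5 should give 10, where the route is rejoined, because the alkene geometry is lost in the cyclization.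

3. Step 9. Hydrolysis or oligomerization of the volatile dienyl triflate 13 under the aqueous basic conditions may outrun transmetalation of the alkylborane. The fallback builds the diene after the coupling from a stable vinyl bromide. It sets out from 10: hydroboration as in step 9 gives 14, which is coupled with commercial 2-bromoprop-2-en-1-ol (PdCl2(dppf), aq. K3PO4, THF/DMF, 50 °C) to the allylic alcohol F6. MnO2 (CH2Cl2, rt) should give the enal F7, and Wittig methylenation (Ph3PCH3Br, KOtBu, THF, 0 °C) comes back to the route at 15.

Further compounds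

F1 | step 7 | allyl sulfone: as 9, with SO2Ph in place of SPh | O=S(=O)(C/C=C\[C@@]1(C)CCC[C@](C)(C(=O)OC)[C@@H]1CCC(C)=O)c1ccccc1
F2 | step 5 | vinyl diester: as 6, with CH=CH2 in place of CHO | C=C[C@@]1(C)CCC[C@](C)(C(=O)OC)[C@@H]1CCC(=O)OC
F3 | step 5 | (E)-allyl sulfide: E isomer of 7 | c1ccccc1SC/C=C/[C@@]1(C)CCC[C@](C)(C(=O)OC)[C@@H]1CCC(=O)OC
F4 | step 5 | Weinreb amide: E isomer of 8 | c1ccccc1SC/C=C/[C@@]1(C)CCC[C@](C)(C(=O)OC)[C@@H]1CCC(=O)N(C)OC
F5 | step 5 | (E)-keto sulfide: E isomer of 9 | c1ccccc1SC/C=C/[C@@]1(C)CCC[C@](C)(C(=O)OC)[C@@H]1CCC(C)=O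
F6 | step 9 | allylic alcohol: methyl 8α,14-dihydroxy-15-norlabd-13(16)-en-19-oate | C=C(CO)CC[C@@H]1[C@@]2(C)CCC[C@](C)(C(=O)OC)[C@@H]2CC[C@@]1(C)O
F7 | step 9 | enal: methyl 8α-hydroxy-14-oxo-15-norlabd-13(16)-en-19-oate | C=C(C=O)CC[C@@H]1[C@@]2(C)CCC[C@](C)(C(=O)OC)[C@@H]2CC[C@@]1(C)O
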